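C2 of ring C is treated as carbon monoxide, so 12 ⇐ 11 (tetra-O-benzyl ether; one hydrogenolysis frees 5-, 7-, 3'- and 4'-OH).
11 ⇐ 4 + 7 + 8: ring C is cut around C2 in one stroke (C1'–C2, C2–C3, C2–O1) by a Pd-catalysed three-component carbonylative annulation. C2 is carbon monoxide 8, ring B is aryl bromide 7, and ring A with O1, C3 and C4 is o-hydroxyacetophenone 4.
Enabling feature: C2 of the pyran-4-one ring C is an acyl-level carbon bonded only to C1' of ring B, O1 and C3. It can therefore be a CO carbon caught between an aryl–Pd bond and the O1/C3 pair (phenol O and acetyl CH3) on ring A. Ring A is mirror-symmetric about the C4a···C7 axis (O1/5-O, 8-OMe/6-OMe), so ring closure raises no regiochemical question.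
4 ⇐ 1 (dibenzylation, dibromination, double Cu-catalysed methoxylation). 7 ⇐ 5 (Dakin oxidation, dibenzylation), which places Br para to the central oxygen and so gives the 3',4',5' pattern.
Ring order: rings A and B are purchased arenes; ring C is the only ring formed, in step 6.

Key step: step 6

Assumption: the target is a planar, achiral flavone with no stereocentre and no stereogenic axis, so the SMILES defines it fully and no step has to control configuration.

Step 1
Reactants: 1 2',4',6'-trihydroxyacetophenone
Product: 2 1-[2,4-bis(benzyloxy)-6-hydroxyphenyl]ethanone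
Conditions: BnBr (2.1 equiv), K2CO3 (2.2 equiv), DMF, rt → 50 °C
Reagents that add atoms: benzyl bromide, BrCc1ccccc1
Why: Williamson ether synthesis: with two equivalents of halide the 4-OH and one of the two equivalent ortho-OH groups are alkylated, while the remaining ortho-OH is held in a strong hydrogen bond to the acetyl C=O and stays free.

Step 2
Reactants: 2 1-[2,4-bis(benzyloxy)-6-hydroxyphenyl]ethanone
Product: 3 1-[2,4-bis(benzyloxy)-3,5-dibromo-6-hydroxyphenyl]ethanone
Conditions: NBS (2.1 equiv), MeCN, 0 °C → rt, dark
Reagents that add atoms: N-bromosuccinimide, O=C1CCC(=O)N1Br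
Why: Electrophilic aromatic bromination: C3 and C5 are the only free ring carbons and each lies ortho or para to all three oxygen donors, so ring substitution should outrun bromination of the acetyl CH3 or of the benzylic CH2 groups in the dark.

Step 3
Reactants: 3 1-[2,4-bis(benzyloxy)-3,5-dibromo-6-hydroxyphenyl]ethanone
Product: 4 1-[2,4-bis(benzyloxy)-6-hydroxy-3,5-dimethoxyphenyl]ethanone
Conditions: NaOMe (10 equiv, 5.4 M in MeOH), CuBr (30 mol %), DMF, 110 °C, Ar; then 1 M HCl
Reagents that add atoms: sodium methoxide, [Na+].[O-]C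
Why: Copper-catalysed Ullmann-type C–O coupling of aryl bromides with methoxide, the reaction type that converts 3,5-dibromo-4-hydroxybenzaldehyde into syringaldehyde and 6,8-dibromo-5,7-dihydroxyflavones into their 6,8-dimethoxy analogues, to which benzyl ethers and the hindered ketone should be inert.

Step 4
Reactants: 5 5-bromo-2-hydroxy-3-methoxybenzaldehyde
Product: 6 5-bromo-3-methoxybenzene-1,2-diol
Conditions: 30 % H2O2 (1.2 equiv), NaOH (1.1 equiv), H2O/THF, 0 °C → rt, N2; then 1 M HCl
Reagents that add atoms: hydrogen peroxide, OO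
Why: Dakin oxidation: hydroperoxide adds to the aldehyde ortho to the phenoxide, the electron-rich aryl group migrates to oxygen and the aryl formate is hydrolysed, which leaves bromine para to the central oxygen of the new 3-methoxycatechol.

Step 5
Reactants: 6 5-bromo-3-methoxybenzene-1,2-diol
Product: 7 1,2-bis(benzyloxy)-5-bromo-3-methoxybenzene
Conditions: BnBr (2.3 equiv), K2CO3 (2.5 equiv), DMF, 60 °C
Reagents that add atoms: benzyl bromide, BrCc1ccccc1
Why: Double Williamson ether synthesis on both catechol oxygens, to which the aryl bromide and the methyl ether are inert.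

Step 6
Reactants: 4 1-[2,4-bis(benzyloxy)-6-hydroxy-3,5-dimethoxyphenyl]ethanone (1.1 equiv); 7 1,2-bis(benzyloxy)-5-bromo-3-methoxybenzene; 8 carbon monoxide
Product: 11 5,7-bis(benzyloxy)-2-[3,4-bis(benzyloxy)-5-methoxyphenyl]-6,8-dimethoxy-4H-chromen-4-one, via aryl benzoate ester 9 (not isolated), via β-diketone 10 (not isolated)
Conditions: Pd(OAc)2 (3 mol %), dppb (6 mol %), DBU (3 equiv), CO (10 bar), DMF, 120 °C, autoclave
Reagents that add atoms: none
Why: Pd(0) inserts into the C–Br bond of 7 and CO 8 migrates into the aryl–Pd bond, which makes the C1'–C2 bond; the aroyl-Pd species is then taken up by the DBU-generated phenoxide of 4 to give ester 9. DBU enolises the neighbouring acetyl group and a Baker–Venkataraman O-to-C acyl shift through a six-membered cyclic adduct gives β-diketone 10 (C2–C3 bond), a point that direct C-acylation of the enolate by the aroyl-Pd species would reach as well. Ring C closes by 6-exo-trig attack of the released phenol oxygen on the aroyl carbonyl (C2–O1 bond) and loss of water from the 2-hydroxyflavanone, driven by formation of the conjugated pyran-4-one. The closest known reaction type is the palladium-catalysed carbonylative coupling of aryl bromides with 2-hydroxyacetophenones to flavones, itself a merger of aryl halide alkoxycarbonylation with the Baker–Venkataraman flavone synthesis. No stereocentre is formed. The step needs one acylation at one oxygen and CO insertion before capture: 4 offers a single free OH (the later 5- and 7-oxygens are benzylated and every ring carbon is substituted), 7 has a single C–Br bond, the slight excess of 4 holds back a second aroylation at C3, and CO pressure suppresses direct C–O coupling or α-arylation.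

Step 7
Reactants: 11 5,7-bis(benzyloxy)-2-[3,4-bis(benzyloxy)-5-methoxyphenyl]-6,8-dimethoxy-4H-chromen-4-one
Product: 12 5,7,3',4'-tetrahydroxy-6,8,5'-trimethoxyflavone
Conditions: H2 (1 atm), 10 % Pd/C, THF/MeOH 1:1, rt
Reagents that add atoms: none
Why: Catalytic hydrogenolysis of the four benzyl aryl ethers, under which aryl methyl ethers are inert and the conjugated C2=C3 bond of a flavone is normally kept at 1 atm and room temperature if the reaction is stopped after uptake of four equivalents of hydrogen.

Compound list
1 | 2',4',6'-trihydroxyacetophenone | CC(=O)c1c(O)cc(O)cc1O | starting material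
2 | 1-[2,4-bis(benzyloxy)-6-hydroxyphenyl]ethanone | CC(=O)c1c(O)cc(OCc2ccccc2)cc1OCc1ccccc1 | intermediate
3 | 1-[2,4-bis(benzyloxy)-3,5-dibromo-6-hydroxyphenyl]ethanone | CC(=O)c1c(O)c(Br)c(OCc2ccccc2)c(Br)c1OCc1ccccc1 | intermediate
4 | 1-[2,4-bis(benzyloxy)-6-hydroxy-3,5-dimethoxyphenyl]ethanone | CC(=O)c1c(O)c(OC)c(OCc2ccccc2)c(OC)c1OCc1ccccc1 | intermediate
5 | 5-bromo-2-hydroxy-3-methoxybenzaldehyde | COc1cc(Br)cc(C=O)c1O | starting material
6 | 5-bromo-3-methoxybenzene-1,2-diol | COc1cc(Br)cc(O)c1O | intermediate
7 | 1,2-bis(benzyloxy)-5-bromo-3-methoxybenzene | COc1cc(Br)cc(OCc2ccccc2)c1OCc1ccccc1 | intermediate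
8 | carbon monoxide | [C-]#[O+] | starting material
9 | 2-acetyl-3,5-bis(benzyloxy)-4,6-dimethoxyphenyl 3,4-bis(benzyloxy)-5-methoxybenzoate | CC(=O)c1c(OC(=O)c2cc(OC)c(OCc3ccccc3)c(OCc3ccccc3)c2)c(OC)c(OCc2ccccc2)c(OC)c1OCc1ccccc1 | intermediate
10 | 1-[2,4-bis(benzyloxy)-6-hydroxy-3,5-dimethoxyphenyl]-3-[3,4-bis(benzyloxy)-5-methoxyphenyl]propane-1,3-dione | COc1cc(C(=O)CC(=O)c2c(O)c(OC)c(OCc3ccccc3)c(OC)c2OCc2ccccc2)cc(OCc2ccccc2)c1OCc1ccccc1 | intermediate
11 | 5,7-bis(benzyloxy)-2-[3,4-bis(benzyloxy)-5-methoxyphenyl]-6,8-dimethoxy-4H-chromen-4-one | COc1cc(-c2cc(=O)c3c(OCc4ccccc4)c(OC)c(OCc4ccccc4)c(OC)c3o2)cc(OCc2ccccc2)c1OCc1ccccc1 | intermediate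
12 | 5,7,3',4'-tetrahydroxy-6,8,5'-trimethoxyflavone | COc1cc(-c2cc(=O)c3c(O)c(OC)c(O)c(OC)c3o2)cc(O)c1O | target

Total step count: 7
Longest linear sequence: 5 steps (steps 1, 2, 3, 6, 7)

Steps most likely to fail

Step 6.
- **What may go wrong:** The phenoxide of 4 is flanked by an acetyl and a methoxy group, so its capture of the aroyl-palladium species may be slower than reduction or homocoupling of the aryl-palladium species. The cascade may also stall before the acyl shift or before dehydration, and a second aroylation at C3 may set in.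
- **Fallback:** Ring C is closed first, and the same C2–C1' bond is then made by cross-coupling. The fallback sets out from 4 and comes back to the route at 11. Heating 4 with N,N-dimethylformamide dimethyl acetal should give the enaminone (E)-1-[2,4-bis(benzyloxy)-6-hydroxy-3,5-dimethoxyphenyl]-3-(dimethylamino)prop-2-en-1-one F1. Aqueous HCl in CH2Cl2 should close this, with loss of dimethylamine, to 5,7-bis(benzyloxy)-6,8-dimethoxy-4H-chromen-4-one F2. Deprotonation of the vinylic C2–H next to O1 with TMPZnCl·LiCl in THF should give [5,7-bis(benzyloxy)-6,8-dimethoxy-4-oxo-4H-chromen-2-yl]zinc chloride F3. Negishi coupling of this zinc reagent with 7 (Pd(OAc)2, SPhos, THF, 50 °C) should then give 11.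

Step 3.
- **What may go wrong:** Reductive loss of bromine may compete with C–O bond formation, above all at the C3–Br bond flanked by two benzyloxy groups. The second substitution may remain incomplete, and hot methoxide may strip benzyl groups.
- **Fallback:** The two methoxy groups are bought with the ring, and the phenolic oxygens are introduced instead, at less crowded C–Br bonds. The fallback sets out in place of 1, with purchased 2,6-dimethoxyphenol F4 replacing 1 as the source of ring A, and comes back to the route at 4. O-Benzylation (BnBr, K2CO3, DMF) should give 2-(benzyloxy)-1,3-dimethoxybenzene F5. Two equivalents of NBS in MeCN should brominate the two positions para to a methoxy group and give 3-(benzyloxy)-1,5-dibromo-2,4-dimethoxybenzene F6. Palladium-catalysed hydroxylation (Pd2(dba)3, tBuXPhos, KOH, dioxane/H2O, 100 °C) should give 5-(benzyloxy)-4,6-dimethoxybenzene-1,3-diol F7. Houben–Hoesch acylation (MeCN, ZnCl2, HCl, Et2O, 0 °C; then H2O, reflux) at the only free ring carbon should give 1-[4-(benzyloxy)-2,6-dihydroxy-3,5-dimethoxyphenyl]ethanone F8. One equivalent of BnBr with K2CO3 should then alkylate one of the two equivalent ortho-OH groups to give 4.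

Step 7.
- **What may go wrong:** The C2=C3 bond may be over-reduced, cleavage of the crowded 5-O-benzyl group may be incomplete, and the catechol may oxidise in air while the catalyst is filtered off.
- **Fallback:** A non-reductive cleavage is used, followed by purification through a stable derivative. The fallback sets out from 11 and comes back to the route at 12. BCl3 with pentamethylbenzene as benzyl cation scavenger (CH2Cl2, −78 °C) should cleave the four benzyl ethers without touching C2=C3, and at this temperature the aryl methyl ethers should persist. The crude polyphenol is peracetylated (Ac2O, pyridine) to 5,7,3',4'-tetraacetoxy-6,8,5'-trimethoxyflavone F9. This derivative can be purified without air sensitivity, and acid methanolysis (cat. HCl, degassed MeOH) should return 12.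

Further compounds
F1 | step 6 | (E)-1-[2,4-bis(benzyloxy)-6-hydroxy-3,5-dimethoxyphenyl]-3-(dimethylamino)prop-2-en-1-one | CN(C)/C=C/C(=O)c1c(O)c(OC)c(OCc2ccccc2)c(OC)c1OCc1ccccc1
F2 | step 6 | 5,7-bis(benzyloxy)-6,8-dimethoxy-4H-chromen-4-one | O=c1ccoc2c(OC)c(OCc3ccccc3)c(OC)c(OCc3ccccc3)c12
F3 | step 6 | [5,7-bis(benzyloxy)-6,8-dimethoxy-4-oxo-4H-chromen-2-yl]zinc chloride | Cl[Zn]c1cc(=O)c2c(OCc3ccccc3)c(OC)c(OCc3ccccc3)c(OC)c2o1
F4 | step 3 | 2,6-dimethoxyphenol (purchased) | COc1cccc(OC)c1O
F5 | step 3 | 2-(benzyloxy)-1,3-dimethoxybenzene | COc1cccc(OC)c1OCc1ccccc1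
F6 | step 3 | 3-(benzyloxy)-1,5-dibromo-2,4-dimethoxybenzene | COc1c(Br)cc(Br)c(OC)c1OCc1ccccc1
F7 | step 3 | 5-(benzyloxy)-4,6-dimethoxybenzene-1,3-diol | COc1c(O)cc(O)c(OC)c1OCc1ccccc1
F8 | step 3 | 1-[4-(benzyloxy)-2,6-dihydroxy-3,5-dimethoxyphenyl]ethanone | CC(=O)c1c(O)c(OC)c(OCc2ccccc2)c(OC)c1O
F9 | step 7 | 5,7,3',4'-tetraacetoxy-6,8,5'-trimethoxyflavone | COc1cc(-c2cc(=O)c3c(OC(C)=O)c(OC)c(OC(C)=O)c(OC)c3o2)cc(OC(C)=O)c1OC(C)=O
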